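**Retrosynthetic overview**
1. Target ⇐ chelation-controlled 5-O-demethylation and O-debenzylation of a 3'-O-benzyl-3-hydroxy-5,6,7,8-tetramethoxyflavone.
2. That flavonol ⇐ C3 hydroxylation (DMDO epoxidation, then isomerisation) of the flavone ⇐ iodine/DMSO oxidative cyclisation of a 2'-hydroxychalcone.
3. Chalcone ⇐ key C–C bond by Claisen–Schmidt aldol condensation of 2'-hydroxy-3',4',5',6'-tetramethoxyacetophenone (ring A) with 3-benzyloxy-4,5-dimethoxybenzaldehyde (ring B).
4. Ring A ketone ⇐ 3,4,5-trimethoxyphenol (acetylation, bromination, methoxylation); ring B aldehyde ⇐ 3-bromo-4,5-dimethoxybenzaldehyde (acetal, Br→OH, benzylation, deprotection).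
5. Rings A and B are bought as benzenes; ring C (the pyranone) is the only ring formed, after the aldol step.

Assumption: the target is an achiral flavonol with no stereocentre, so no enantiocontrol is needed; the only stereo-element on the route is the (E)-alkene of chalcone 14, which is consumed in step 9.

**Route**

Step 1
Reactants: 1 3,4,5-trimethoxyphenol
Product: 3 1-(2-hydroxy-4,5,6-trimethoxyphenyl)ethanone, via difluoroboron chelate 2 (not isolated)
Conditions: AcOH (solvent), BF3·OEt2 (3 equiv), 90 °C, 3 h; then 10% aq NaOAc, rt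
Reagents that add atoms: acetic acid, CC(=O)O
Why: BF3-promoted Friedel–Crafts C-acetylation goes to one of the two equivalent ortho positions of the electron-rich phenol (para is blocked), and the ortho-hydroxy ketone is held as its BF2 chelate until aqueous hydrolysis, which prevents a second acylation.

Step 2
Reactants: 3 1-(2-hydroxy-4,5,6-trimethoxyphenyl)ethanone
Product: 4 1-(3-bromo-2-hydroxy-4,5,6-trimethoxyphenyl)ethanone
Conditions: NBS (1.05 equiv), MeCN, 0 °C → rt, 1 h
Reagents that add atoms: N-bromosuccinimide, O=C1CCC(=O)N1Br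
Why: electrophilic aromatic bromination at the single remaining ring C–H (ortho to OH, para to OMe) is much faster than α-bromination of the chelated ketone.

Step 3
Reactants: 4 1-(3-bromo-2-hydroxy-4,5,6-trimethoxyphenyl)ethanone
Product: 5 1-(2-hydroxy-3,4,5,6-tetramethoxyphenyl)ethanone
Conditions: NaOMe (25% in MeOH, 8 equiv), CuBr (0.3 equiv), DMF, 110 °C, 6 h, N2; then 2 M HCl
Reagents that add atoms: sodium methoxide, [Na+].[O-]C
Why: Ullmann-type copper-catalysed methoxylation of the aryl bromide, assisted by the ortho phenoxide (the reactivity that turns 5-bromovanillin into syringaldehyde), installs the fifth ring oxygen.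

Step 4
Reactants: 6 3-bromo-4,5-dimethoxybenzaldehyde
Product: 7 2-(3-bromo-4,5-dimethoxyphenyl)-1,3-dioxolane
Conditions: ethylene glycol (3 equiv), p-TsOH·H2O (5 mol%), toluene, reflux, Dean–Stark, 4 h
Reagents that add atoms: ethylene glycol, OCCO
Why: acid-catalysed acetalisation with azeotropic removal of water masks the aldehyde against the organolithium of the next step.

Step 5
Reactants: 7 2-(3-bromo-4,5-dimethoxyphenyl)-1,3-dioxolane
Product: 10 5-(1,3-dioxolan-2-yl)-2,3-dimethoxyphenol, via aryllithium 8 (not isolated), via lithium aryltrimethoxyborate 9 (not isolated)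
Conditions: n-BuLi (1.1 equiv), THF, −78 °C, 30 min; B(OMe)3 (1.5 equiv), −78 °C → rt; then 30% aq H2O2 (3 equiv), 0 °C → rt, 2 h
Reagents that add atoms: hydrogen peroxide, OO
Why: bromine–lithium exchange, borylation and peroxide oxidation (1,2-aryl shift from boron to oxygen) put the hydroxyl exactly on the carbon that carried bromine, and the dioxolane is inert to all three operations.

Step 6
Reactants: 10 5-(1,3-dioxolan-2-yl)-2,3-dimethoxyphenol
Product: 11 2-[3-(benzyloxy)-4,5-dimethoxyphenyl]-1,3-dioxolane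
Conditions: BnBr (1.2 equiv), K2CO3 (2 equiv), DMF, rt → 50 °C, 4 h
Reagents that add atoms: benzyl bromide, BrCc1ccccc1
Why: Williamson ether synthesis on the only free phenol gives a benzyl ether that survives base, iodine/DMSO and DMDO and is later removed by hydrogenolysis.

Step 7
Reactants: 11 2-[3-(benzyloxy)-4,5-dimethoxyphenyl]-1,3-dioxolane
Product: 12 3-(benzyloxy)-4,5-dimethoxybenzaldehyde
Conditions: 1 M aq HCl, THF, rt, 2 h
Reagents that add atoms: water, O
Why: acid-catalysed acetal hydrolysis frees the aldehyde while the benzyl and methyl ethers are untouched.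

Step 8
Reactants: 5 1-(2-hydroxy-3,4,5,6-tetramethoxyphenyl)ethanone; 12 3-(benzyloxy)-4,5-dimethoxybenzaldehyde
Product: 14 (E)-3-[3-(benzyloxy)-4,5-dimethoxyphenyl]-1-(2-hydroxy-3,4,5,6-tetramethoxyphenyl)prop-2-en-1-one, via racemic aldol adduct 13 (not isolated)
Conditions: KOH (50% aq, 10 equiv), EtOH, 0 °C → rt, 36 h; then 2 M HCl to pH 3
Reagents that add atoms: none
Why: Claisen–Schmidt (crossed aldol) condensation pairs the only enolisable partner (the methyl ketone) with the only electrophile (the non-enolisable aldehyde), and E1cB dehydration of the aldol gives the conjugated (E)-enone, erasing the transient carbinol stereocentre.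

Step 9
Reactants: 14 (E)-3-[3-(benzyloxy)-4,5-dimethoxyphenyl]-1-(2-hydroxy-3,4,5,6-tetramethoxyphenyl)prop-2-en-1-one
Product: 16 2-[3-(benzyloxy)-4,5-dimethoxyphenyl]-5,6,7,8-tetramethoxy-4H-chromen-4-one, via racemic flavanone 15 (not isolated)
Conditions: I2 (10 mol%), DMSO, 120 °C, 3 h; aq Na2S2O3 work-up
Reagents that add atoms: none
Why: iodine-catalysed oxidative cyclisation: intramolecular oxa-Michael addition of the 2'-phenol closes ring C, then α-iodination and HI elimination dehydrogenate the flavanone while DMSO re-oxidises HI, so the flavanone stereocentre disappears.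

Step 10
Reactants: 16 2-[3-(benzyloxy)-4,5-dimethoxyphenyl]-5,6,7,8-tetramethoxy-4H-chromen-4-one
Product: 18 2-[3-(benzyloxy)-4,5-dimethoxyphenyl]-3-hydroxy-5,6,7,8-tetramethoxy-4H-chromen-4-one, via racemic flavone epoxide 17 (not isolated)
Conditions: DMDO (ca. 0.08 M in acetone, 3 equiv), CH2Cl2, 0 °C → rt, 16 h; evaporate; then p-TsOH·H2O (5 mol%), CH2Cl2, rt, 1 h
Reagents that add atoms: dimethyldioxirane, CC1(C)OO1
Why: DMDO epoxidation of the enol-ether-like C2=C3 bond followed by acid-catalysed opening to the C2 oxocarbenium ion and loss of H-3 gives net C3 hydroxylation, and the fully etherified substrate has no free phenol for the oxidant to attack.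

Step 11
Reactants: 18 2-[3-(benzyloxy)-4,5-dimethoxyphenyl]-3-hydroxy-5,6,7,8-tetramethoxy-4H-chromen-4-one
Product: 19 3-hydroxy-2-(3-hydroxy-4,5-dimethoxyphenyl)-5,6,7,8-tetramethoxy-4H-chromen-4-one
Conditions: H2 (1 atm), 10% Pd/C, EtOAc–MeOH 1:1, rt, 3 h
Reagents that add atoms: none
Why: catalytic hydrogenolysis cleaves the benzyl aryl ether cleanly, and the flavonol C2=C3 bond and the methyl ethers are stable at 1 atm and rt.

Step 12
Reactants: 19 3-hydroxy-2-(3-hydroxy-4,5-dimethoxyphenyl)-5,6,7,8-tetramethoxy-4H-chromen-4-one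
Product: 20 3,5-dihydroxy-2-(3-hydroxy-4,5-dimethoxyphenyl)-6,7,8-trimethoxy-4H-chromen-4-one (3-demethyldigicitrin)
Conditions: AlCl3 (anhydrous, 6 equiv), MeCN, 0 °C → 45 °C, 3 h; then 2 M aq HCl, 60 °C, 30 min
Reagents that add atoms: none
Why: chelation-controlled Lewis-acid ether cleavage: only the 5-OMe peri to the C4 carbonyl can sit in a six-membered aluminium chelate, so chloride demethylates it by SN2 attack and the other five methyl ethers are left intact.

**Compound list**
1 | 3,4,5-trimethoxyphenol | COc1cc(O)cc(OC)c1OC | starting material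
2 | difluoroboron chelate of 3 (not isolated) | CC1=[O+][B-](F)(F)Oc2cc(OC)c(OC)c(OC)c12 | intermediate
3 | 1-(2-hydroxy-4,5,6-trimethoxyphenyl)ethanone | CC(=O)c1c(O)cc(OC)c(OC)c1OC | intermediate
4 | 1-(3-bromo-2-hydroxy-4,5,6-trimethoxyphenyl)ethanone | CC(=O)c1c(O)c(Br)c(OC)c(OC)c1OC | intermediate
5 | 1-(2-hydroxy-3,4,5,6-tetramethoxyphenyl)ethanone | CC(=O)c1c(O)c(OC)c(OC)c(OC)c1OC | intermediate
6 | 3-bromo-4,5-dimethoxybenzaldehyde | COc1cc(C=O)cc(Br)c1OC | starting material
7 | 2-(3-bromo-4,5-dimethoxyphenyl)-1,3-dioxolane | COc1cc(C2OCCO2)cc(Br)c1OC | intermediate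
8 | [5-(1,3-dioxolan-2-yl)-2,3-dimethoxyphenyl]lithium (not isolated) | [Li]c1cc(C2OCCO2)cc(OC)c1OC | intermediate
9 | lithium [5-(1,3-dioxolan-2-yl)-2,3-dimethoxyphenyl]trimethoxyborate (not isolated) | [Li+].CO[B-](OC)(OC)c1cc(C2OCCO2)cc(OC)c1OC | intermediate
10 | 5-(1,3-dioxolan-2-yl)-2,3-dimethoxyphenol | COc1cc(C2OCCO2)cc(O)c1OC | intermediate
11 | 2-[3-(benzyloxy)-4,5-dimethoxyphenyl]-1,3-dioxolane | COc1cc(C2OCCO2)cc(OCc2ccccc2)c1OC | intermediate
12 | 3-(benzyloxy)-4,5-dimethoxybenzaldehyde | COc1cc(C=O)cc(OCc2ccccc2)c1OC | intermediate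
13 | 3-[3-(benzyloxy)-4,5-dimethoxyphenyl]-3-hydroxy-1-(2-hydroxy-3,4,5,6-tetramethoxyphenyl)propan-1-one (racemic; not isolated) | COc1cc(C(O)CC(=O)c2c(O)c(OC)c(OC)c(OC)c2OC)cc(OCc2ccccc2)c1OC | intermediate
14 | (E)-3-[3-(benzyloxy)-4,5-dimethoxyphenyl]-1-(2-hydroxy-3,4,5,6-tetramethoxyphenyl)prop-2-en-1-one | COc1cc(/C=C/C(=O)c2c(O)c(OC)c(OC)c(OC)c2OC)cc(OCc2ccccc2)c1OC | intermediate
15 | 2-[3-(benzyloxy)-4,5-dimethoxyphenyl]-5,6,7,8-tetramethoxychroman-4-one (racemic; not isolated) | COc1cc(C2CC(=O)c3c(OC)c(OC)c(OC)c(OC)c3O2)cc(OCc2ccccc2)c1OC | intermediate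
16 | 2-[3-(benzyloxy)-4,5-dimethoxyphenyl]-5,6,7,8-tetramethoxy-4H-chromen-4-one | COc1cc(-c2cc(=O)c3c(OC)c(OC)c(OC)c(OC)c3o2)cc(OCc2ccccc2)c1OC | intermediate
17 | 2,3-epoxy-2-[3-(benzyloxy)-4,5-dimethoxyphenyl]-5,6,7,8-tetramethoxychroman-4-one (racemic; not isolated) | COc1cc(C23OC2C(=O)c2c(OC)c(OC)c(OC)c(OC)c2O3)cc(OCc2ccccc2)c1OC | intermediate
18 | 2-[3-(benzyloxy)-4,5-dimethoxyphenyl]-3-hydroxy-5,6,7,8-tetramethoxy-4H-chromen-4-one | COc1cc(-c2oc3c(OC)c(OC)c(OC)c(OC)c3c(=O)c2O)cc(OCc2ccccc2)c1OC | intermediate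
19 | 3-hydroxy-2-(3-hydroxy-4,5-dimethoxyphenyl)-5,6,7,8-tetramethoxy-4H-chromen-4-one | COc1cc(-c2oc3c(OC)c(OC)c(OC)c(OC)c3c(=O)c2O)cc(O)c1OC | intermediate
20 | 3,5-dihydroxy-2-(3-hydroxy-4,5-dimethoxyphenyl)-6,7,8-trimethoxy-4H-chromen-4-one (3-demethyldigicitrin; achiral) | COc1cc(-c2oc3c(OC)c(OC)c(OC)c(O)c3c(=O)c2O)cc(O)c1OC | target

**Step count**
Total: 12 steps (3 for the ring A ketone, 4 for the ring B aldehyde, 5 after convergence).
Longest linear sequence: 9 steps (6 → 7 → 10 → 11 → 12 → 14 → 16 → 18 → 19 → 20).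

**Three steps most likely to fail, with fallbacks**

Step 3 (copper-catalysed methoxylation of a bromide flanked on both sides, with a methyl ketone present). The risks are hydrodebromination back to 3 and incomplete conversion. Fallback, setting out from 3 and coming back at 5: introduce the oxygen through a formyl group instead of a halide. Duff formylation of 3 (hexamethylenetetramine, TFA, 80 °C, then aq HCl) at the only free ring position gives 3-acetyl-2-hydroxy-4,5,6-trimethoxybenzaldehyde F1. Dakin oxidation (H2O2 1.05 equiv, aq NaOH, 0 °C, under N2; the aldehyde reacts far faster than the ketone) gives 1-(2,3-dihydroxy-4,5,6-trimethoxyphenyl)ethanone F2. Selective methylation of the non-chelated 3-hydroxyl through the dianion (NaH 2.1 equiv, DMSO–THF, MeI 1.0 equiv) returns 5.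

Step 10 (DMDO 3-hydroxylation). The risks are slow epoxidation of a hindered 5-methoxyflavone and competing oxidation of the benzyl ether or the electron-rich rings. Fallback, setting out from 16 and coming back at 18: make the C3–O bond by metalation instead of epoxidation. LDA (1.2 equiv, THF, −78 °C) removes H-3 to give the 3-lithio derivative of 16, F3. B(OMe)3 traps it as lithium trimethoxy(flavon-3-yl)borate F4. Oxidation in the same pot with 30% H2O2 gives 18.

Step 12 (selective cleavage of one of six methyl ethers with two free phenols present). The risks are additional loss of the 6-OMe or the 4'-OMe, or incomplete reaction. Fallback, setting out from 5 (and using 12) and coming back at 20: carry the 5-oxygen as a benzyl ether so that the end-game is one hydrogenolysis.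
- BCl3 (CH2Cl2, −78 → 0 °C) removes the methyl ether ortho to the acetyl group of 5 to give symmetrical 1-(2,6-dihydroxy-3,4,5-trimethoxyphenyl)ethanone F5.
- Mono-benzylation (BnBr 1.0 equiv, K2CO3, acetone, reflux; the second hydroxyl stays chelated to the ketone) gives 1-[2-(benzyloxy)-6-hydroxy-3,4,5-trimethoxyphenyl]ethanone F6.
- Claisen–Schmidt condensation with 12 (KOH, EtOH) gives (E)-1-[2-(benzyloxy)-6-hydroxy-3,4,5-trimethoxyphenyl]-3-[3-(benzyloxy)-4,5-dimethoxyphenyl]prop-2-en-1-one F7.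
- I2/DMSO gives 5-(benzyloxy)-2-[3-(benzyloxy)-4,5-dimethoxyphenyl]-6,7,8-trimethoxy-4H-chromen-4-one F8.
- DMDO then p-TsOH gives 5-(benzyloxy)-2-[3-(benzyloxy)-4,5-dimethoxyphenyl]-3-hydroxy-6,7,8-trimethoxy-4H-chromen-4-one F9.
- H2 over Pd/C removes both benzyl groups and gives 20.

**Further compounds**
F1 | step 3 | 3-acetyl-2-hydroxy-4,5,6-trimethoxybenzaldehyde | CC(=O)c1c(O)c(C=O)c(OC)c(OC)c1OC
F2 | step 3 | 1-(2,3-dihydroxy-4,5,6-trimethoxyphenyl)ethanone | CC(=O)c1c(O)c(O)c(OC)c(OC)c1OC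
F3 | step 10 | {2-[3-(benzyloxy)-4,5-dimethoxyphenyl]-5,6,7,8-tetramethoxy-4-oxo-4H-chromen-3-yl}lithium | COc1cc(-c2oc3c(OC)c(OC)c(OC)c(OC)c3c(=O)c2[Li])cc(OCc2ccccc2)c1OC
F4 | step 10 | lithium {2-[3-(benzyloxy)-4,5-dimethoxyphenyl]-5,6,7,8-tetramethoxy-4-oxo-4H-chromen-3-yl}trimethoxyborate | [Li+].COc1cc(-c2oc3c(OC)c(OC)c(OC)c(OC)c3c(=O)c2[B-](OC)(OC)OC)cc(OCc2ccccc2)c1OC
F5 | step 12 | 1-(2,6-dihydroxy-3,4,5-trimethoxyphenyl)ethanone | CC(=O)c1c(O)c(OC)c(OC)c(OC)c1O
F6 | step 12 | 1-[2-(benzyloxy)-6-hydroxy-3,4,5-trimethoxyphenyl]ethanone | CC(=O)c1c(O)c(OC)c(OC)c(OC)c1OCc1ccccc1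
F7 | step 12 | (E)-1-[2-(benzyloxy)-6-hydroxy-3,4,5-trimethoxyphenyl]-3-[3-(benzyloxy)-4,5-dimethoxyphenyl]prop-2-en-1-one | COc1cc(/C=C/C(=O)c2c(O)c(OC)c(OC)c(OC)c2OCc2ccccc2)cc(OCc2ccccc2)c1OC
F8 | step 12 | 5-(benzyloxy)-2-[3-(benzyloxy)-4,5-dimethoxyphenyl]-6,7,8-trimethoxy-4H-chromen-4-one | COc1cc(-c2cc(=O)c3c(OCc4ccccc4)c(OC)c(OC)c(OC)c3o2)cc(OCc2ccccc2)c1OC
F9 | step 12 | 5-(benzyloxy)-2-[3-(benzyloxy)-4,5-dimethoxyphenyl]-3-hydroxy-6,7,8-trimethoxy-4H-chromen-4-one | COc1cc(-c2oc3c(OC)c(OC)c(OC)c(OCc4ccccc4)c3c(=O)c2O)cc(OCc2ccccc2)c1OC
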